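Atoms are numbered as in the hydroazulene (C1–C2 epoxide, C3a/C8a fusion, C4 isopropyl, C5 ester, C7 carbinol). Everything rests on cutting the C3–C3a bond: the oxygenated five-membered ring then unravels to a C1 ketone carrying a C2-methyl vinyl arm on C8a of the seven-membered ring, and the stereocentre at C4, next door to C3a, can bias the ring-closing rotation. A silicon-directed Nazarov cyclisation closes this ring in one operation, parks the alkene at C2=C3 and sets C3a and C8a. Its precursor is a linalool-derived cycloheptene already bearing C4, C5 and C7, acylated at C8a by an (E)-2-methyl-3-(trimethylsilyl)acryloyl group.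

Key step: step 11

Remark: the open-chain C4/C5 relationship required by the target is syn, so the pentenylborane of step 4 must be Z, and delivery to the re face of aldehyde 5 calls for the isopinocampheyl reagent derived from (−)-α-pinene.
Remark: both oxygens are carried as tert-butyldimethylsilyl ethers, the tertiary C7 ether included, because a silyl group lost from O7 under FeCl3 would free an oxygen placed to add across the ring to C3a of the activated dienone.
Remark: commercial (R)-linalool of high enantiomeric purity is assumed, and the C1 carbinol centres made in steps 9 and 12 are carried as epimer mixtures because both are erased later.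

Step 1
Reactants: 1 (R)-linalool
Product: 2 tert-butyl{[(3R)-3,7-dimethylocta-1,6-dien-3-yl]oxy}dimethylsilane
Conditions: TBSOTf, 2,6-lutidine, CH2Cl2, 0 °C → rt
Reagents that add atoms: tert-butyldimethylsilyl trifluoromethanesulfonate, CC(C)(C)[Si](C)(C)OS(=O)(=O)C(F)(F)F
Why: Silyl ether formation from the silyl triflate is fast even at a tertiary allylic oxygen and leaves the C7 stereocentre of 1 untouched.

Step 2
Reactants: 2 tert-butyl{[(3R)-3,7-dimethylocta-1,6-dien-3-yl]oxy}dimethylsilane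
Product: 4 (3R)-3-[(tert-butyldimethylsilyl)oxy]-3,7-dimethyloct-6-en-1-ol, via alkyl-9-BBN adduct 3 (not isolated)
Conditions: 9-BBN, THF, 0 °C → rt; NaBO3·4H2O, THF/H2O, rt
Reagents that add atoms: sodium perborate tetrahydrate, [Na+].[O-]OB=O.O.O.O.O
Why: Anti-Markovnikov hydroboration–oxidation, in which 9-BBN adds only to the monosubstituted vinyl group (boron on the terminal carbon, the trisubstituted alkene being far slower) and mild perborate oxidation replaces boron by oxygen without disturbing the silyl ether.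

Step 3
Reactants: 4 (3R)-3-[(tert-butyldimethylsilyl)oxy]-3,7-dimethyloct-6-en-1-ol
Product: 5 (3R)-3-[(tert-butyldimethylsilyl)oxy]-3,7-dimethyloct-6-enal
Conditions: TEMPO (10 mol%), PhI(OAc)2, CH2Cl2, rt
Reagents that add atoms: none
Why: Nitroxyl-catalysed oxidation of the primary alcohol stops at the aldehyde and tolerates the alkene and the silyl ether, and the quaternary C7 centre cannot epimerise.

Step 4
Reactants: 5 (3R)-3-[(tert-butyldimethylsilyl)oxy]-3,7-dimethyloct-6-enal; 6 (Z)-4-methylpent-2-ene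
Product: 11 (3S,4S,6R)-6-[(tert-butyldimethylsilyl)oxy]-6,10-dimethyl-3-(propan-2-yl)undeca-1,9-dien-4-ol, via pentenylpotassium 7 (not isolated), via borate complex 8 (not isolated), via pentenylborane 9 (not isolated), via borinate ester 10 (not isolated)
Conditions: 6, n-BuLi, KOt-Bu, THF, −78 → −45 °C; (+)-Ipc2BOMe [from (−)-α-pinene], −78 °C; BF3·OEt2; 5, −78 °C; NaBO3·4H2O, THF/H2O, rt
Reagents that add atoms: none
Why: Asymmetric allylboration of Brown type through a closed chair (Zimmerman–Traxler) transition state, in which deprotonation of 6 at its methyl group keeps the Z geometry that becomes the syn C4/C5 relationship, while the isopinocampheyl ligands direct the pentenyl group to the re face of the aldehyde and so set C5 and C4 under reagent control, the remote quaternary C7 centre having little influence.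

Step 5
Reactants: 11 (3S,4S,6R)-6-[(tert-butyldimethylsilyl)oxy]-6,10-dimethyl-3-(propan-2-yl)undeca-1,9-dien-4-ol
Product: 12 (3S,4S,6R)-4,6-bis[(tert-butyldimethylsilyl)oxy]-6,10-dimethyl-3-(propan-2-yl)undeca-1,9-diene
Conditions: TBSOTf, 2,6-lutidine, CH2Cl2, −78 → 0 °C
Reagents that add atoms: tert-butyldimethylsilyl trifluoromethanesulfonate, CC(C)(C)[Si](C)(C)OS(=O)(=O)C(F)(F)F
Why: Silyl ether formation with the reactive triflate protects the hindered secondary C5 hydroxyl for the oxidation and Lewis acid steps ahead without touching any stereocentre.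

Step 6
Reactants: 12 (3S,4S,6R)-4,6-bis[(tert-butyldimethylsilyl)oxy]-6,10-dimethyl-3-(propan-2-yl)undeca-1,9-diene
Product: 14 (4R,6S,7S)-4,6-bis[(tert-butyldimethylsilyl)oxy]-4-methyl-7-(propan-2-yl)non-8-enal, via ozonide 13 (not isolated)
Conditions: O3, CH2Cl2, −78 °C (Sudan Red 7B end point); PPh3, −78 °C → rt
Reagents that add atoms: ozone, [O-][O+]=O
Why: Chemoselective ozonolysis, since the electron-rich trisubstituted alkene is consumed far faster than the hindered monosubstituted vinyl group (dye end point) and phosphine reduction of ozonide 13 releases the C1 aldehyde.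

Step 7
Reactants: 14 (4R,6S,7S)-4,6-bis[(tert-butyldimethylsilyl)oxy]-4-methyl-7-(propan-2-yl)non-8-enal
Product: 15 (4R,6S,7S)-4,6-bis[(tert-butyldimethylsilyl)oxy]-4-methyl-2-methylidene-7-(propan-2-yl)non-8-enal
Conditions: 37% aq CH2O, pyrrolidine (10 mol%), EtCO2H (10 mol%), i-PrOH, 45 °C
Reagents that add atoms: formaldehyde, C=O
Why: Organocatalytic α-methylenation (Mannich condensation of the enamine with formaldehyde, then elimination of the amine) at C8a, the only enolisable position, installs the 1,1-disubstituted alkene needed for ring closure.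

Step 8
Reactants: 15 (4R,6S,7S)-4,6-bis[(tert-butyldimethylsilyl)oxy]-4-methyl-2-methylidene-7-(propan-2-yl)non-8-enal
Product: 16 (3S,4S,6R)-4,6-bis[(tert-butyldimethylsilyl)oxy]-6-methyl-3-(propan-2-yl)cyclohept-1-ene-1-carbaldehyde
Conditions: second-generation Grubbs catalyst (5 mol%), CH2Cl2 (0.005 M), 40 °C
Reagents that add atoms: none
Why: Ring-closing olefin metathesis, in which the ruthenium carbene initiates at the terminal vinyl group and closes onto the electron-poor 1,1-disubstituted alkene, which cannot homodimerise, to form the trisubstituted C3a=C8a bond of the seven-membered ring, helped by the fully substituted C7 in the tether and involving no stereocentre.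

Step 9
Reactants: 16 (3S,4S,6R)-4,6-bis[(tert-butyldimethylsilyl)oxy]-6-methyl-3-(propan-2-yl)cyclohept-1-ene-1-carbaldehyde; 17 trimethyl(prop-1-yn-1-yl)silane
Product: 20 (2E)-1-[(3S,4S,6R)-4,6-bis[(tert-butyldimethylsilyl)oxy]-6-methyl-3-(propan-2-yl)cyclohept-1-en-1-yl]-2-methyl-3-(trimethylsilyl)prop-2-en-1-ol (both C1 epimers), via titanacyclopropene 18 (not isolated), via oxatitanacycle 19 (not isolated)
Conditions: 17, Ti(Oi-Pr)4, i-PrMgCl, Et2O, −78 → −50 °C; 16, −78 → −40 °C; H2O
Reagents that add atoms: none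
Why: Titanium alkoxide-mediated reductive coupling of an alkyne with an aldehyde, in which the divalent titanium complex 18 inserts the aldehyde into its Ti–C bond remote from silicon and protonolysis of the remaining Ti–C(Si) bond of 19 with retention leaves hydrogen cis to the carbinol, that is the E vinylsilane with the methyl group on C2, while the new C1 centre forms as a mixture that is erased in step 10.

Step 10
Reactants: 20 (2E)-1-[(3S,4S,6R)-4,6-bis[(tert-butyldimethylsilyl)oxy]-6-methyl-3-(propan-2-yl)cyclohept-1-en-1-yl]-2-methyl-3-(trimethylsilyl)prop-2-en-1-ol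
Product: 21 (2E)-1-[(3S,4S,6R)-4,6-bis[(tert-butyldimethylsilyl)oxy]-6-methyl-3-(propan-2-yl)cyclohept-1-en-1-yl]-2-methyl-3-(trimethylsilyl)prop-2-en-1-one
Conditions: Dess–Martin periodinane, NaHCO3, CH2Cl2, 0 °C → rt
Reagents that add atoms: none
Why: Dess–Martin oxidation of the doubly allylic carbinol under bicarbonate buffering gives the cross-conjugated dienone without acid that could attack the vinylsilane or trigger premature cyclisation.

Step 11
Reactants: 21 (2E)-1-[(3S,4S,6R)-4,6-bis[(tert-butyldimethylsilyl)oxy]-6-methyl-3-(propan-2-yl)cyclohept-1-en-1-yl]-2-methyl-3-(trimethylsilyl)prop-2-en-1-one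
Product: 24 (3aS,4S,5S,7R,8aS)-5,7-bis[(tert-butyldimethylsilyl)oxy]-2,7-dimethyl-4-(propan-2-yl)-3a,4,5,6,7,8-hexahydroazulen-1(8aH)-one, via iron dienolate 22 (not isolated), via cis-fused epimer 23 (not isolated)
Conditions: FeCl3 (1.1 equiv), CH2Cl2, −50 → −10 °C; aq NaHCO3; crude + DBU (0.2 equiv), CH2Cl2, rt
Reagents that add atoms: none
Why: Coordination of FeCl3 to the C1 carbonyl of 21 turns the dienone into a pentadienyl cation delocalised from C3a to C3, and this four-electron system ring-closes in the conrotatory sense required of a thermal reaction, making the C3–C3a bond; the oxyallyl cation so formed is quenched regioselectively because the C3–Si bond lies β to its C2 terminus and is cut by chloride, leaving the C2=C3 alkene and iron dienolate 22, which is protonated at C8a on work-up. The closest known reaction type is the FeCl3-promoted silicon-directed Nazarov cyclisation of β-silyl divinyl ketones. The one ring closed is the five-membered carbocycle, by conrotatory 4π electrocyclisation through the C3–C3a bond. C3a is controlled by the neighbouring C4 stereocentre, whose isopropyl group shields one face of the cycloheptenyl terminus so that C3 swings onto the other face, and C8a is controlled thermodynamically, the DBU treatment converging any cis-fused epimer 23 on the trans-fused ketone expected to be the more stable hydroazulenone. The step needs positional selectivity for the C2=C3 alkene (secured by silicon, which leaves as Me3SiCl), facial selectivity at C3a (secured by C4) and inertness of both oxygens (secured by the bulky silyl ethers, which also keep O7 from adding across the ring to C3a).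

Step 12
Reactants: 24 (3aS,4S,5S,7R,8aS)-5,7-bis[(tert-butyldimethylsilyl)oxy]-2,7-dimethyl-4-(propan-2-yl)-3a,4,5,6,7,8-hexahydroazulen-1(8aH)-one
Product: 25 (3aR,4S,5S,7R,8aS)-5,7-bis[(tert-butyldimethylsilyl)oxy]-2,7-dimethyl-4-(propan-2-yl)-1,3a,4,5,6,7,8,8a-octahydroazulen-1-ol (C1 epimers)
Conditions: NaBH4, CeCl3·7H2O, MeOH, −40 → 0 °C
Reagents that add atoms: none
Why: Luche reduction, in which cerium-activated borohydride adds 1,2 to the enone so that the C2=C3 alkene and the C8a configuration are kept, the C1 carbinol epimers being used together because C1 becomes trigonal in step 13.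

Step 13
Reactants: 25 (3aR,4S,5S,7R,8aS)-5,7-bis[(tert-butyldimethylsilyl)oxy]-2,7-dimethyl-4-(propan-2-yl)-1,3a,4,5,6,7,8,8a-octahydroazulen-1-ol
Product: 28 (3aR,4S,5S,7R,8aS)-5,7-bis[(tert-butyldimethylsilyl)oxy]-2,7-dimethyl-4-(propan-2-yl)-3,3a,4,5,6,7,8,8a-octahydroazulene, via sulfonylhydrazine 26 (not isolated), via allylic diazene 27 (not isolated)
Conditions: 2-nitrobenzenesulfonylhydrazide, PPh3, DEAD, THF, −30 °C → rt
Reagents that add atoms: none
Why: Mitsunobu displacement of the allylic alcohol by the sulfonylhydrazide nitrogen gives 26, which loses arenesulfinic acid on warming to the allylic diazene 27, whose sigmatropic (retro-ene) loss of N2 delivers hydrogen to C3 and moves the alkene to C1=C2 (reductive 1,3-transposition), so that C3 becomes a methylene group and C3a and C8a are untouched.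

Step 14
Reactants: 28 (3aR,4S,5S,7R,8aS)-5,7-bis[(tert-butyldimethylsilyl)oxy]-2,7-dimethyl-4-(propan-2-yl)-3,3a,4,5,6,7,8,8a-octahydroazulene
Product: 29 (3aR,4S,5S,7R,8aS)-2,7-dimethyl-4-(propan-2-yl)-3,3a,4,5,6,7,8,8a-octahydroazulene-5,7-diol
Conditions: TBAF, THF, 60 °C
Reagents that add atoms: none
Why: Fluoride-mediated desilylation, driven by the Si–F bond, frees both hydroxyls from a substrate that at this stage holds no base- or fluoride-sensitive group.

Step 15
Reactants: 29 (3aR,4S,5S,7R,8aS)-2,7-dimethyl-4-(propan-2-yl)-3,3a,4,5,6,7,8,8a-octahydroazulene-5,7-diol; 30 4-acetoxybenzoyl chloride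
Product: 31 (3aR,4S,5S,7R,8aS)-7-hydroxy-2,7-dimethyl-4-(propan-2-yl)-3,3a,4,5,6,7,8,8a-octahydroazulen-5-yl 4-acetoxybenzoate
Conditions: Et3N, DMAP (10 mol%), CH2Cl2, 0 °C → rt
Reagents that add atoms: none
Why: DMAP-catalysed acylation by the acid chloride takes place at the secondary C5 hydroxyl only, the tertiary C7 hydroxyl being too hindered, and proceeds with retention at C5.

Step 16
Reactants: 31 (3aR,4S,5S,7R,8aS)-7-hydroxy-2,7-dimethyl-4-(propan-2-yl)-3,3a,4,5,6,7,8,8a-octahydroazulen-5-yl 4-acetoxybenzoate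
Product: 32 (1S,2R,3aR,4S,5S,7R,8aS)-1,2-epoxy-7-hydroxy-2,7-dimethyl-4-(propan-2-yl)decahydroazulen-5-yl 4-acetoxybenzoate
Conditions: VO(acac)2 (5 mol%), t-BuOOH, CH2Cl2, 0 °C → rt
Reagents that add atoms: tert-butyl hydroperoxide, CC(C)(C)OO
Why: Hydroxyl-directed epoxidation, in which the vanadate ester of the tertiary C7 hydroxyl, lying on the same face of the bicycle as the C8a–C1 bond, delivers oxygen to that face of the trisubstituted C1=C2 alkene and so sets C1 and C2, the cis relationship also preventing the hydroxyl from opening the epoxide.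

Step 17
Reactants: 32 (1S,2R,3aR,4S,5S,7R,8aS)-1,2-epoxy-7-hydroxy-2,7-dimethyl-4-(propan-2-yl)decahydroazulen-5-yl 4-acetoxybenzoate
Product: 33 (1S,2R,3aR,4S,5S,7R,8aS)-1,2-epoxy-7-hydroxy-2,7-dimethyl-4-(propan-2-yl)decahydroazulen-5-yl 4-hydroxybenzoate (CNP0245441.1)
Conditions: K2CO3 (0.2 equiv), MeOH, 0 °C
Reagents that add atoms: none
Why: Chemoselective transesterification, since the aryl acetate is far more electrophilic than the hindered secondary benzoate, which is further deactivated once the para-phenoxide forms, so that catalytic carbonate in cold methanol leaves the ester, the epoxide and all stereocentres intact.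

Compound list
1 | (R)-linalool | CC(C)=CCC[C@@](C)(O)C=C | starting material
2 | tert-butyl{[(3R)-3,7-dimethylocta-1,6-dien-3-yl]oxy}dimethylsilane | CC(C)=CCC[C@@](C)(O[Si](C)(C)C(C)(C)C)C=C | intermediate
3 | anti-Markovnikov 9-BBN adduct of 2 (boron on the terminal carbon, C7 unchanged) | CC(C)=CCC[C@@](C)(O[Si](C)(C)C(C)(C)C)CCB1C2CCCC1CCC2 | intermediate (not isolated)
4 | (3R)-3-[(tert-butyldimethylsilyl)oxy]-3,7-dimethyloct-6-en-1-ol | CC(C)=CCC[C@@](C)(O[Si](C)(C)C(C)(C)C)CCO | intermediate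
5 | (3R)-3-[(tert-butyldimethylsilyl)oxy]-3,7-dimethyloct-6-enal | CC(C)=CCC[C@@](C)(O[Si](C)(C)C(C)(C)C)CC=O | intermediate
6 | (Z)-4-methylpent-2-ene | C/C=C\C(C)C | starting material
7 | (Z)-4-methylpent-2-en-1-ylpotassium | [K]C/C=C\C(C)C | intermediate (not isolated)
8 | potassium methoxy[(Z)-4-methylpent-2-en-1-yl]bis(isopinocampheyl)borate, isopinocampheyl groups from (−)-α-pinene | [K+].CO[B-](C/C=C\C(C)C)([C@H]1C[C@H]2C[C@@H]([C@@H]1C)C2(C)C)[C@H]1C[C@H]2C[C@@H]([C@@H]1C)C2(C)C | intermediate (not isolated)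
9 | [(Z)-4-methylpent-2-en-1-yl]bis(isopinocampheyl)borane | CC(C)/C=C\CB([C@H]1C[C@H]2C[C@@H]([C@@H]1C)C2(C)C)[C@H]1C[C@H]2C[C@@H]([C@@H]1C)C2(C)C | intermediate (not isolated)
10 | O-bis(isopinocampheyl)boryl ether (borinate) of 11 | C=C[C@H](C(C)C)[C@@H](OB([C@H]1C[C@H]2C[C@@H]([C@@H]1C)C2(C)C)[C@H]1C[C@H]2C[C@@H]([C@@H]1C)C2(C)C)C[C@](C)(O[Si](C)(C)C(C)(C)C)CCC=C(C)C | intermediate (not isolated)
11 | (3S,4S,6R)-6-[(tert-butyldimethylsilyl)oxy]-6,10-dimethyl-3-(propan-2-yl)undeca-1,9-dien-4-ol | C=C[C@H](C(C)C)[C@@H](O)C[C@](C)(O[Si](C)(C)C(C)(C)C)CCC=C(C)C | intermediate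
12 | (3S,4S,6R)-4,6-bis[(tert-butyldimethylsilyl)oxy]-6,10-dimethyl-3-(propan-2-yl)undeca-1,9-diene | C=C[C@H](C(C)C)[C@@H](O[Si](C)(C)C(C)(C)C)C[C@](C)(O[Si](C)(C)C(C)(C)C)CCC=C(C)C | intermediate
13 | ozonide (3,3-dimethyl-1,2,4-trioxolane) of the trisubstituted alkene of 12 | C=C[C@H](C(C)C)[C@@H](O[Si](C)(C)C(C)(C)C)C[C@](C)(O[Si](C)(C)C(C)(C)C)CCC1OOC(C)(C)O1 | intermediate (not isolated)
14 | (4R,6S,7S)-4,6-bis[(tert-butyldimethylsilyl)oxy]-4-methyl-7-(propan-2-yl)non-8-enal | C=C[C@H](C(C)C)[C@@H](O[Si](C)(C)C(C)(C)C)C[C@](C)(O[Si](C)(C)C(C)(C)C)CCC=O | intermediate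
15 | (4R,6S,7S)-4,6-bis[(tert-butyldimethylsilyl)oxy]-4-methyl-2-methylidene-7-(propan-2-yl)non-8-enal | C=C[C@H](C(C)C)[C@@H](O[Si](C)(C)C(C)(C)C)C[C@](C)(O[Si](C)(C)C(C)(C)C)CC(=C)C=O | intermediate
16 | (3S,4S,6R)-4,6-bis[(tert-butyldimethylsilyl)oxy]-6-methyl-3-(propan-2-yl)cyclohept-1-ene-1-carbaldehyde | CC(C)[C@H]1C=C(C=O)C[C@@](C)(O[Si](C)(C)C(C)(C)C)C[C@@H]1O[Si](C)(C)C(C)(C)C | intermediate
17 | trimethyl(prop-1-yn-1-yl)silane | CC#C[Si](C)(C)C | starting material
18 | diisopropoxy[η2-1-(trimethylsilyl)propyne]titanium (titanacyclopropene) | CC1=C([Si](C)(C)C)[Ti]1(OC(C)C)OC(C)C | intermediate (not isolated)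
19 | 2,2-diisopropoxy-1-oxa-2-titanacyclopent-3-ene from 18 and 16 (Ti on the silyl-bearing carbon, methyl on C2, cycloheptenyl on the carbinol carbon) | CC(C)[C@H]1C=C(C2O[Ti](OC(C)C)(OC(C)C)C([Si](C)(C)C)=C2C)C[C@@](C)(O[Si](C)(C)C(C)(C)C)C[C@@H]1O[Si](C)(C)C(C)(C)C | intermediate (not isolated)
20 | (2E)-1-[(3S,4S,6R)-4,6-bis[(tert-butyldimethylsilyl)oxy]-6-methyl-3-(propan-2-yl)cyclohept-1-en-1-yl]-2-methyl-3-(trimethylsilyl)prop-2-en-1-ol (both C1 epimers) | CC(C)[C@H]1C=C(C(O)/C(C)=C/[Si](C)(C)C)C[C@@](C)(O[Si](C)(C)C(C)(C)C)C[C@@H]1O[Si](C)(C)C(C)(C)C | intermediate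
21 | (2E)-1-[(3S,4S,6R)-4,6-bis[(tert-butyldimethylsilyl)oxy]-6-methyl-3-(propan-2-yl)cyclohept-1-en-1-yl]-2-methyl-3-(trimethylsilyl)prop-2-en-1-one (key-step precursor) | CC(C)[C@H]1C=C(C(=O)/C(C)=C/[Si](C)(C)C)C[C@@](C)(O[Si](C)(C)C(C)(C)C)C[C@@H]1O[Si](C)(C)C(C)(C)C | intermediate
22 | dichloroiron dienolate of 24 (C1–O–Fe, C1=C8a, C2=C3) | CC(C)[C@H]1[C@@H]2C=C(C)C(O[Fe](Cl)Cl)=C2C[C@@](C)(O[Si](C)(C)C(C)(C)C)C[C@@H]1O[Si](C)(C)C(C)(C)C | intermediate (not isolated)
23 | cis-fused (3aS,4S,5S,7R,8aR) epimer of 24 | CC(C)[C@H]1[C@@H]2C=C(C)C(=O)[C@@H]2C[C@@](C)(O[Si](C)(C)C(C)(C)C)C[C@@H]1O[Si](C)(C)C(C)(C)C | intermediate (not isolated)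
24 | (3aS,4S,5S,7R,8aS)-5,7-bis[(tert-butyldimethylsilyl)oxy]-2,7-dimethyl-4-(propan-2-yl)-3a,4,5,6,7,8-hexahydroazulen-1(8aH)-one (key-step product) | CC(C)[C@H]1[C@@H]2C=C(C)C(=O)[C@H]2C[C@@](C)(O[Si](C)(C)C(C)(C)C)C[C@@H]1O[Si](C)(C)C(C)(C)C | intermediate
25 | (3aR,4S,5S,7R,8aS)-5,7-bis[(tert-butyldimethylsilyl)oxy]-2,7-dimethyl-4-(propan-2-yl)-1,3a,4,5,6,7,8,8a-octahydroazulen-1-ol (C1 epimers) | CC(C)[C@H]1[C@@H]2C=C(C)C(O)[C@H]2C[C@@](C)(O[Si](C)(C)C(C)(C)C)C[C@@H]1O[Si](C)(C)C(C)(C)C | intermediate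
26 | N-(2-nitrobenzenesulfonyl)-N-(C1-allyl)hydrazine from 25 | CC(C)[C@H]1[C@@H]2C=C(C)C(N(N)S(=O)(=O)c3ccccc3[N+](=O)[O-])[C@H]2C[C@@](C)(O[Si](C)(C)C(C)(C)C)C[C@@H]1O[Si](C)(C)C(C)(C)C | intermediate (not isolated)
27 | C1 monoalkyl (allylic) diazene | CC(C)[C@H]1[C@@H]2C=C(C)C(N=N)[C@H]2C[C@@](C)(O[Si](C)(C)C(C)(C)C)C[C@@H]1O[Si](C)(C)C(C)(C)C | intermediate (not isolated)
28 | (3aR,4S,5S,7R,8aS)-5,7-bis[(tert-butyldimethylsilyl)oxy]-2,7-dimethyl-4-(propan-2-yl)-3,3a,4,5,6,7,8,8a-octahydroazulene | CC(C)[C@H]1[C@@H]2CC(C)=C[C@H]2C[C@@](C)(O[Si](C)(C)C(C)(C)C)C[C@@H]1O[Si](C)(C)C(C)(C)C | intermediate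
29 | (3aR,4S,5S,7R,8aS)-2,7-dimethyl-4-(propan-2-yl)-3,3a,4,5,6,7,8,8a-octahydroazulene-5,7-diol | CC(C)[C@H]1[C@@H]2CC(C)=C[C@H]2C[C@@](C)(O)C[C@@H]1O | intermediate
30 | 4-acetoxybenzoyl chloride | CC(=O)Oc1ccc(cc1)C(Cl)=O | starting material
31 | (3aR,4S,5S,7R,8aS)-7-hydroxy-2,7-dimethyl-4-(propan-2-yl)-3,3a,4,5,6,7,8,8a-octahydroazulen-5-yl 4-acetoxybenzoate | CC(C)[C@H]1[C@@H]2CC(C)=C[C@H]2C[C@@](C)(O)C[C@@H]1OC(=O)c1ccc(OC(C)=O)cc1 | intermediate
32 | (1S,2R,3aR,4S,5S,7R,8aS)-1,2-epoxy-7-hydroxy-2,7-dimethyl-4-(propan-2-yl)decahydroazulen-5-yl 4-acetoxybenzoate | CC(C)[C@H]1[C@@H]2C[C@@]3(C)O[C@H]3[C@H]2C[C@@](C)(O)C[C@@H]1OC(=O)c1ccc(OC(C)=O)cc1 | intermediate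
33 | (1S,2R,3aR,4S,5S,7R,8aS)-1,2-epoxy-7-hydroxy-2,7-dimethyl-4-(propan-2-yl)decahydroazulen-5-yl 4-hydroxybenzoate (CNP0245441.1) | CC(C)[C@H]1[C@@H]2C[C@@]3(C)O[C@H]3[C@H]2C[C@@](C)(O)C[C@@H]1OC(=O)c1ccc(O)cc1 | target

Total step count: 17. Longest linear sequence: 17 steps from (R)-linalool (1); no fragment needs separate preparation.

Steps most likely to fail

Step 11 (key step). The cyclisation may close on both faces of C3a if the C4 isopropyl group biases the rotation too weakly, FeCl3 may strip a silyl ether and open the way to transannular capture, or the ring fusion may not converge on the trans ketone. The fallback replaces the electrocyclisation by a conjugate addition and aldol cyclopentannulation; it sets out from 16 and comes back at 24. Ethylmagnesium bromide (THF, −78 °C) should add to 16 to give 1-[(3S,4S,6R)-4,6-bis(silyloxy)-6-methyl-3-(propan-2-yl)cyclohept-1-en-1-yl]propan-1-ol F1, and Dess–Martin oxidation should give the corresponding ethyl ketone F2. Vinylmagnesium bromide with CuBr·SMe2 and Me3SiCl (THF, −78 °C, then dilute acid) should deliver the vinyl group to C3a anti to the C4 isopropyl group and, after equilibration at C8a, give the trans vinyl ketone F3. Ozonolysis (O3, CH2Cl2, −78 °C; PPh3) should then give the keto aldehyde F4, and intramolecular aldol condensation (KOH, MeOH, rt) between C2 and the C3 aldehyde should close the 2-methylcyclopentenone and rejoin the route at 24.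

Step 13. The Mitsunobu displacement may be slow at the hindered C1 carbinol, the nucleophile may attack C3 instead of C1 (which would return the untransposed alkene), or the activated alcohol may eliminate to a diene. The fallback sets out from 24, skips step 12 and comes back at 28. p-Toluenesulfonylhydrazide (EtOH, 50 °C) should convert 24 into the tosylhydrazone F5; catecholborane (CHCl3, 0 °C) followed by NaOAc·3H2O at reflux should reduce the C=N bond, and the allylic diazene so formed should lose N2 with migration of the alkene to C1=C2, giving 28.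

Step 8. Initiation at the hindered vinyl group may be slow, leaving the α-methylene aldehyde to oligomerise or to deactivate the ruthenium carbene. The fallback postpones ring closure until the aldehyde has been used; it sets out from 15 and comes back at 20. The titanium-mediated coupling of step 9 should be applied to 15 and 17 to give the acyclic (2E)-dienol F6, and the ring should then be closed on this allylic alcohol (second-generation Hoveyda–Grubbs catalyst, toluene, 80 °C), which gives 20.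

Further compounds
F1 | step 11 | 1-[(3S,4S,6R)-4,6-bis[(tert-butyldimethylsilyl)oxy]-6-methyl-3-(propan-2-yl)cyclohept-1-en-1-yl]propan-1-ol (C1 epimers) | CC(C)[C@H]1C=C(C(O)CC)C[C@@](C)(O[Si](C)(C)C(C)(C)C)C[C@@H]1O[Si](C)(C)C(C)(C)C
F2 | step 11 | 1-[(3S,4S,6R)-4,6-bis[(tert-butyldimethylsilyl)oxy]-6-methyl-3-(propan-2-yl)cyclohept-1-en-1-yl]propan-1-one | CC(C)[C@H]1C=C(C(=O)CC)C[C@@](C)(O[Si](C)(C)C(C)(C)C)C[C@@H]1O[Si](C)(C)C(C)(C)C
F3 | step 11 | trans-(C8a-propanoyl)(C3a-vinyl)cycloheptane, vinyl anti to the C4 isopropyl group, C5 and C7 silyl ethers as in 16 | CC(C)[C@H]1[C@H](C=C)[C@@H](C(=O)CC)C[C@@](C)(O[Si](C)(C)C(C)(C)C)C[C@@H]1O[Si](C)(C)C(C)(C)C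
F4 | step 11 | keto aldehyde from F3 (C3 formyl on C3a, propanoyl on C8a) | CC(C)[C@H]1[C@H](C=O)[C@@H](C(=O)CC)C[C@@](C)(O[Si](C)(C)C(C)(C)C)C[C@@H]1O[Si](C)(C)C(C)(C)C
F5 | step 13 | p-toluenesulfonylhydrazone of 24 | CC(C)[C@H]1[C@@H]2C=C(C)C(=NNS(=O)(=O)c3ccc(C)cc3)[C@H]2C[C@@](C)(O[Si](C)(C)C(C)(C)C)C[C@@H]1O[Si](C)(C)C(C)(C)C
F6 | step 8 | (1E,6R,8S,9S)-6,8-bis[(tert-butyldimethylsilyl)oxy]-2,6-dimethyl-4-methylidene-9-(propan-2-yl)-1-(trimethylsilyl)undeca-1,10-dien-3-ol (C3 epimers) | C=C[C@H](C(C)C)[C@@H](O[Si](C)(C)C(C)(C)C)C[C@](C)(O[Si](C)(C)C(C)(C)C)CC(=C)C(O)/C(C)=C/[Si](C)(C)C
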